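Late in the maple run, at 4.00 h, E stands at 11% and X at 15% of the two charged together, with D at 50%. J turns E into D and X into Z, while Q may interconvert E and X until it decays to G. The new flask is more dilute than maple.

- maple: E 1.1 M; X 1.1 M; J 2.2 equiv; Q 0.24 mol%; run made earlier
- flask: E 0.80 M; J 2.20 equiv; Q 0.24 mol%; X 0.80 M; time 4.0 h

maple run (percent of the E and X together charged)

| time / h | E / % | X / % | D / % |
|---|---|---|---|
| 0.500 | 37 | 37 | 22 |
| 1.00 | 27 | 32 | 27 |
| 1.50 | 24 | 27 | 33 |
| 2.50 | 17 | 22 | 43 |
| 3.00 | 14 | 18 | 42 |
| 4.00 | 11 | 15 | 50 |

(each reading ± 1.5 percentage points)

- J is single-handed; E and X are mirror images of each other, charged as a racemate, each of them at the stated concentration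
- the analysis behind the earlier runs scatters by 1.5 percentage points, standard deviation
- what may be going on: J + E -> D; E + Q <-> X + Q; Q -> G; J <-> L; J + X -> Z
- an excess is the difference of the two amounts in percent of their sum
- an excess is below zero if the other one leads
- no earlier run changes the charge of Q; that part of a forecast is a guess
- the handed part of J does not stay in what it makes, so the products of the two hands are mirror images too

1. part of the E and X charged together that has reacted at 4.0 h
2. excess of D over Z in the product at 4.0 h
3. excess of X over E among what is left of the two at 4.0 h

Z is what the maple sum lacks, 24.0%, so D over Z reads 2.08. Two extremes solve in the head. If Q holds E equal to X, both fall alike and that split is the selectivity factor. If Q does nothing, each hand falls first order in its own constant with the same J, so the logarithm of the fraction of E left, over that for X, equals the selectivity factor. For maple this ratio reads 1.26, each input scattering by 1.5 percentage points. Call it the resolution index: 1 under full racemisation, the selectivity factor without any. Maple's readings lie nearer the racemising extreme.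

The flask keeps maple's ratios of J and Q to E at 0.727 of its concentration, so consumption and racemisation slow together, but a first-order death of Q does not. The reckoning made here therefore puts the flask's index above maple's.

The forecast gives 63%, 34% and 14%, holding that “Q dies relatively sooner”; these numbers imply an index of 1.33, above maple's reading.

The flask gives 65.6%, 33.3% and 18.8%.

    J + E → D (k = 0.0100 L mol⁻¹ min⁻¹)
    E + Q ⇌ X + Q, rate k2*[Q]*[E] forward; the back reaction follows from the equilibrium constant (k = 51.0 L mol⁻¹ min⁻¹)
    Q → G (k = 0.0260 min⁻¹)
    J ⇌ L (K = 0.720, k = 0.0190 min⁻¹)
    J + X → Z (k = 0.00450 L mol⁻¹ min⁻¹)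

The flask's index is 1.43, above maple's reading. In the flask Q has a half-life of 0.44 h by its decay alone, shorter than the 0.944 h by which the J + X path has done half of its turnover up to 4.0 h, and at 2.00 h Q stands at 4.42% of its charge with 49.8% of the E and X together reacted. The neighbour flask charged with 0.06 mol% of Q has an index of 1.73 and an excess of X over E of 28.4%.

All runs are calculated for substances that don't exist; scatter was added.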